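The beta run opens the case: substrate plus target stands at 93.4% of the charge at 25.0 min, but at 67.5% at 90.0 min, while target falls too. So you can read target as a way station with an unseen exit.

the same everywhere: substrate 0.47 M; reagent 0.517 M

| run | free catalyst | temperature | remark | time |
|---|---|---|---|---|
| delta | 12 mM | 45 °C | run made earlier |  |
| beta | 46 mM | 78 °C | run made earlier |  |
| larch | 23 mM | 60 °C |  | 5.0 h |
| elm | 23 mM | 30 °C |  | 5.0 h |
| ash | 23 mM | 90 °C |  | 5.0 h |

delta run (percent of the substrate charged)

| time / h | target / % | substrate / % |
|---|---|---|
| 0.667 | 3.7 | 95.7 |
| 2.00 | 11.6 | 86.9 |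
| 4.00 | 18.0 | 82.8 |
| 6.00 | 22.0 | 74.4 |
| 8.00 | 25.2 | 71.0 |

beta run (percent of the substrate charged)

| time / min | target / % | substrate / % |
|---|---|---|
| 8.00 | 13.9 | 81.4 |
| 25.0 | 15.0 | 78.4 |
| 50.0 | 12.2 | 69.4 |
| 80.0 | 9.9 | 61.8 |
| 90.0 | 8.7 | 58.8 |

(each reading ± 1 percentage point)

1. the flask that comes out highest in amount of target, in percent of the substrate charged, or "all alike" when all lie within 1.5 percentage points (larch / elm / ash / all alike)
2. target at the end, in percent of the substrate charged, larch
3. target at the end, in percent of the substrate charged, elm
4. target at the end, in percent of the substrate charged, ash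



Follow one target molecule. At each moment it stays or leaves, a first-order loss with a time constant. The balance counts what has left, however fast target is being made, so the time constant is mean target times the window, divided by the balance lost.

In beta the balance loses 26 percentage points, which gives 0.496 h. In delta it loses 3.2 points between first and last reading, which gives 33.1 h. Both are rough readings: the scatter is 1 point per reading.

Take ln of the time constant as straight in temperature. At 60 °C the target life, the mean time a target molecule lasts, is then 4.90 h. Elm and ash lie outside the two runs, so their values are rougher.

My reckoning runs as follows. Ash gets 0.108 h, far shorter than the 5.0 h run, so I expect ash near zero. Elm gets 224 hours, far longer than the run, so elm keeps what it makes. Larch's life matches the run, so larch loses a real part of its target. The life does not rank larch against elm; that needs the speed of making.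

The forecast gives 20% for larch, 22% for elm and 0.3% for ash, and names elm: “Elm edges larch, though this is uncertain”.

The flasks give 19.0% for larch, 14.9% for elm and 0.0369% for ash, so larch comes highest.

    substrate + reagent + free catalyst ⇌ target + free catalyst, rate k1*[substrate]*[reagent]*[free catalyst] forward; the back reaction follows from the equilibrium constant (K = 1.10 M⁻¹, k = 34.2 M⁻² h⁻¹, Ea = 67.0 kJ mol⁻¹, ΔH = −35.0 kJ mol⁻¹)
    free catalyst → spent catalyst (k = 0.0373 h⁻¹, Ea = 116 kJ mol⁻¹)
    target → over-reaction product (k = 0.198 h⁻¹, Ea = 113 kJ mol⁻¹)
    (constants at 60 °C)

The run in larch lasts 1.02 target lives, and target holds 19.0% of the charge beside 19.2% over-reaction product. Now take the neighbour of ash, the same flask run at 75 °C. Its target life, from larch's and beta's, is 0.726 h, so its run lasts 6.89 lives and target should not stay. Of the 54.7% of substrate consumed there, nearly all stands as over-reaction product, 50.5%, and target is 4.19%.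

The data stem from a simulated flask for an exercise; the scatter is artificial.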